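**Retrosynthetic overview**

1. Locants: lactone O1, C2(=O), C3(CH2OH), C4H, C5; chain C6H=, C7H(CH3) (S), C8H2, C9H=C10H, C11(CH3)=C12H, C13H2, C14H2, then the 3,4-disubstituted furan. The butenolide is the only ring made (both furans are bought) and is formed last. The O1–C5 and C4–C5 bonds are both cut, giving (Z)-2-(hydroxymethyl)-3-iodoacrylic acid and the (S)-configured C20 terminal alkyne HC5≡C6–C7; one Pd/Cu coupling–lactonisation cascade unites them through the (Z)-2-en-4-ynoic acid.
2. Enabling feature: O1 sits on sp2 C5 of an enol ester whose exocyclic C5=C6 bond is Z, and the endocyclic C3=C4 bond holds the C2 carboxyl and C5 cis. This is exactly the anti adduct of a carboxylate O–H across a C5≡C6 triple bond in the 5-exo-dig mode.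
3. Alkyne: C5≡C6 by Ohira–Bestmann homologation of the C6 aldehyde; C7 set by Evans alkylation (C7–C8 bond) of (R)-4-benzyl-3-propanoyloxazolidin-2-one with the (2E,4E)-dienyl bromide.
4. Dienyl bromide: C9=C10 by Horner–Wadsworth–Emmons and C11=C12 by Wittig olefination from the 3-(furyl)propanal; the bis-furan by two successive Br/Li exchanges on 3,4-dibromofuran (furan-3-carbaldehyde, then oxetane).
5. Iodo acid: iodide-triggered aldol (β-iodo Morita–Baylis–Hillman type) of methyl propiolate with formaldehyde, then saponification.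

Key step: step 15

**Route**

Step 1
Reactants: 1 3,4-dibromofuran; 2 furan-3-carbaldehyde
Product: 4 (4-bromofuran-3-yl)(furan-3-yl)methanol, via (4-bromofuran-3-yl)lithium 3 (not isolated)
Conditions: n-BuLi (1.0 equiv), Et2O, −78 °C; then 2, −78 °C; H2O
Reagents that add atoms: none
Why: Bromine–lithium exchange on one C–Br bond of the symmetrical dibromide is fast at −78 °C and the 3-furyllithium adds 1,2 to the aldehyde (halogen–metal exchange/carbonyl addition); the new carbinol centre is racemic and is deleted in step 2.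

Step 2
Reactants: 4 (4-bromofuran-3-yl)(furan-3-yl)methanol
Product: 5 3-bromo-4-(furan-3-ylmethyl)furan
Conditions: Et3SiH (3 equiv), TFA (2 equiv), CH2Cl2, −20 to 0 °C
Reagents that add atoms: none
Why: Ionic hydrogenation: the bis-furyl-stabilised carbocation formed from the carbinol is trapped by hydride from the silane in large excess at low temperature, which should outrun Friedel–Crafts oligomerisation and leaves the C–Br bond untouched.

Step 3
Reactants: 5 3-bromo-4-(furan-3-ylmethyl)furan; 6 oxetane
Product: 8 3-[4-(furan-3-ylmethyl)furan-3-yl]propan-1-ol, via [4-(furan-3-ylmethyl)furan-3-yl]lithium 7 (not isolated)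
Conditions: n-BuLi, THF, −78 °C; then 6, BF3·OEt2, −78 °C; H2O
Reagents that add atoms: none
Why: Br/Li exchange outpaces deprotonation of the diarylmethane CH2 at −78 °C, and BF3-assisted SN2 ring opening of oxetane by the 3-furyllithium installs C12–C14 with the terminal hydroxyl in one operation.

Step 4
Reactants: 8 3-[4-(furan-3-ylmethyl)furan-3-yl]propan-1-ol
Product: 9 3-[4-(furan-3-ylmethyl)furan-3-yl]propanal
Conditions: Dess–Martin periodinane, pyridine, CH2Cl2, 0 °C to rt
Reagents that add atoms: none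
Why: Dess–Martin oxidation takes the primary alcohol to the aldehyde under buffered conditions that both acid-sensitive furans should tolerate.

Step 5
Reactants: 9 3-[4-(furan-3-ylmethyl)furan-3-yl]propanal; 10 2-(triphenyl-λ5-phosphanylidene)propanal
Product: 11 (E)-5-[4-(furan-3-ylmethyl)furan-3-yl]-2-methylpent-2-enal
Conditions: toluene, 90 °C
Reagents that add atoms: none
Why: Wittig olefination with the stabilised formyl ylide should give the trisubstituted (E)-2-methyl-2-enal, which fixes the C11=C12 geometry.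

Step 6
Reactants: 11 (E)-5-[4-(furan-3-ylmethyl)furan-3-yl]-2-methylpent-2-enal; 12 triethyl phosphonoacetate
Product: 13 ethyl (2E,4E)-7-[4-(furan-3-ylmethyl)furan-3-yl]-4-methylhepta-2,4-dienoate
Conditions: NaH, THF, 0 °C to rt
Reagents that add atoms: none
Why: Horner–Wadsworth–Emmons olefination of the enal with the stabilised phosphonate anion should give the (E)-C9=C10 bond.

Step 7
Reactants: 13 ethyl (2E,4E)-7-[4-(furan-3-ylmethyl)furan-3-yl]-4-methylhepta-2,4-dienoate
Product: 14 (2E,4E)-7-[4-(furan-3-ylmethyl)furan-3-yl]-4-methylhepta-2,4-dien-1-ol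
Conditions: DIBAL-H (2.2 equiv), CH2Cl2, −78 °C; Rochelle salt
Reagents that add atoms: none
Why: DIBAL-H 1,2-reduction of the dienoate gives the allylic alcohol without touching the diene or the furans.

Step 8
Reactants: 14 (2E,4E)-7-[4-(furan-3-ylmethyl)furan-3-yl]-4-methylhepta-2,4-dien-1-ol
Product: 15 3-[(3E,5E)-7-bromo-4-methylhepta-3,5-dien-1-yl]-4-(furan-3-ylmethyl)furan
Conditions: CBr4, PPh3, CH2Cl2, −20 to 0 °C; used crude
Reagents that add atoms: tetrabromomethane, BrC(Br)(Br)Br
Why: The Appel reaction converts the primary dienylic alcohol into the bromide by SN2 displacement of the oxyphosphonium under neutral conditions, so both olefin geometries should be kept.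

Step 9
Reactants: 15 3-[(3E,5E)-7-bromo-4-methylhepta-3,5-dien-1-yl]-4-(furan-3-ylmethyl)furan; 16 (R)-4-benzyl-3-propanoyloxazolidin-2-one
Product: 18 (R)-4-benzyl-3-[(2S,4E,6E)-9-[4-(furan-3-ylmethyl)furan-3-yl]-2,6-dimethylnona-4,6-dienoyl]oxazolidin-2-one, via sodium (Z)-enolate 17 (not isolated)
Conditions: NaHMDS, THF, −78 °C; then 15, −78 to −40 °C
Reagents that add atoms: none
Why: Evans asymmetric alkylation: the chelated sodium (Z)-enolate is alkylated at the primary carbon of the dienylic bromide on the face opposite the benzyl group, which with the (R)-auxiliary sets C7 as (S), and the minor diastereomer is separable by chromatography.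

Step 10
Reactants: 18 (R)-4-benzyl-3-[(2S,4E,6E)-9-[4-(furan-3-ylmethyl)furan-3-yl]-2,6-dimethylnona-4,6-dienoyl]oxazolidin-2-one
Product: 19 (2S,4E,6E)-9-[4-(furan-3-ylmethyl)furan-3-yl]-2,6-dimethylnona-4,6-dien-1-ol
Conditions: LiBH4, MeOH (1.1 equiv), Et2O, 0 °C
Reagents that add atoms: none
Why: Reductive cleavage of the N-acyl oxazolidinone by borohydride attack at the exocyclic carbonyl gives the primary alcohol and returns the auxiliary without enolising C7.

Step 11
Reactants: 19 (2S,4E,6E)-9-[4-(furan-3-ylmethyl)furan-3-yl]-2,6-dimethylnona-4,6-dien-1-ol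
Product: 20 (2S,4E,6E)-9-[4-(furan-3-ylmethyl)furan-3-yl]-2,6-dimethylnona-4,6-dienal
Conditions: Dess–Martin periodinane, pyridine, CH2Cl2, 0 °C; used at once
Reagents that add atoms: none
Why: Buffered Dess–Martin oxidation gives the α-branched aldehyde under conditions that should not epimerise C7.

Step 12
Reactants: 20 (2S,4E,6E)-9-[4-(furan-3-ylmethyl)furan-3-yl]-2,6-dimethylnona-4,6-dienal; 21 dimethyl (1-diazo-2-oxopropyl)phosphonate
Product: 23 3-[(3E,5E,8S)-4,8-dimethyldeca-3,5-dien-9-yn-1-yl]-4-(furan-3-ylmethyl)furan, via 1-diazoalkene 22 (not isolated)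
Conditions: K2CO3, MeOH/THF, 0 °C to rt
Reagents that add atoms: none
Why: Seyferth–Gilbert homologation in the Ohira–Bestmann variant: the diazomethylphosphonate anion released by methanolysis adds to the aldehyde, cycloelimination gives the diazoalkene, and loss of N2 with 1,2-hydrogen shift gives the terminal alkyne under mild carbonate conditions intended to preserve C7.

Step 13
Reactants: 24 methyl propiolate; 25 formaldehyde
Product: 27 methyl (Z)-2-(hydroxymethyl)-3-iodoprop-2-enoate, via iodomagnesium 3-iodoallenolate 26 (not isolated)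
Conditions: MgI2 (1.2 equiv), CH2Cl2, 0 °C; monomeric CH2O (cracked paraformaldehyde), −20 to 0 °C; H2O
Reagents that add atoms: magnesium iodide, [Mg+2].[I-].[I-]
Why: β-Iodo Morita–Baylis–Hillman-type reaction: iodide adds to the propiolate and the resulting β-iodoallenolate undergoes aldol addition to formaldehyde in the plane of the CHI terminus on the side of H, not I, so the kinetic product should carry iodine cis to the ester (Z).

Step 14
Reactants: 27 methyl (Z)-2-(hydroxymethyl)-3-iodoprop-2-enoate
Product: 28 (Z)-2-(hydroxymethyl)-3-iodoprop-2-enoic acid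
Conditions: LiOH, THF/H2O, 0 °C; then aq. HCl to pH 2–3
Reagents that add atoms: lithium hydroxide (its oxygen becomes the acid OH), [Li+].[OH-]
Why: Saponification of the methyl ester; the vinylic iodide has only a geminal hydrogen, so no E2 loss of HI is possible and the Z geometry should survive.

Step 15
Reactants: 23 3-[(3E,5E,8S)-4,8-dimethyldeca-3,5-dien-9-yn-1-yl]-4-(furan-3-ylmethyl)furan; 28 (Z)-2-(hydroxymethyl)-3-iodoprop-2-enoic acid
Product: 30 (5Z)-5-[(2S,4E,6E)-9-[4-(furan-3-ylmethyl)furan-3-yl]-2,6-dimethylnona-4,6-dien-1-ylidene]-3-(hydroxymethyl)furan-2(5H)-one, via (Z)-enynoic acid 29 (not isolated)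
Conditions: Pd(PPh3)4 (5 mol %), CuI (10 mol %), Et3N (3 equiv), MeCN, rt, degassed, dark
Reagents that add atoms: none
Why: Oxidative addition of Pd(0) into the vinyl C–I bond of 28, transmetalation with the copper acetylide of 23 and reductive elimination give the (Z)-2-en-4-ynoic acid 29 with retention of olefin geometry; its carboxylate, held cis to the alkyne by the C3=C4 bond, then attacks C5 of the metal-activated triple bond anti to the metal, and protodemetalation releases the lactone. The closest known reaction type is the Pd/Cu-catalysed tandem Sonogashira coupling–lactonisation of (Z)-3-iodoalk-2-enoic acids with terminal alkynes to (Z)-γ-alkylidenebutenolides. The butenolide ring closes in the 5-exo-dig mode by formation of the O1–C5 bond. No stereocentre is created: the exocyclic C5=C6 geometry is set as Z by anti oxymetalation followed by retentive protonation, and C7 is a spectator because the propargylic C–H of 29 is not acidic and the product is only exposed to Et3N at room temperature. The step needs 5-exo over 6-endo closure (2-pyranone) and carboxylate over hydroxyl attack: the Pd/Cu–amine conditions and the alkyl-substituted alkyne favour attack at the proximal alkyne carbon, and the hydroxymethyl group lies trans to the alkyne across C3=C4 and cannot reach it.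

**Compound list**

1 | 3,4-dibromofuran | Brc1cocc1Br | starting material
2 | furan-3-carbaldehyde | O=Cc1ccoc1 | starting material
3 | (4-bromofuran-3-yl)lithium (formed in the flask) | [Li]c1cocc1Br | intermediate
4 | (4-bromofuran-3-yl)(furan-3-yl)methanol (racemic) | OC(c1ccoc1)c1cocc1Br | intermediate
5 | 3-bromo-4-(furan-3-ylmethyl)furan | Brc1cocc1Cc1ccoc1 | intermediate
6 | oxetane | C1COC1 | starting material
7 | [4-(furan-3-ylmethyl)furan-3-yl]lithium (formed in the flask) | [Li]c1cocc1Cc1ccoc1 | intermediate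
8 | 3-[4-(furan-3-ylmethyl)furan-3-yl]propan-1-ol | OCCCc1cocc1Cc1ccoc1 | intermediate
9 | 3-[4-(furan-3-ylmethyl)furan-3-yl]propanal | O=CCCc1cocc1Cc1ccoc1 | intermediate
10 | 2-(triphenyl-λ5-phosphanylidene)propanal | CC(C=O)=P(c1ccccc1)(c1ccccc1)c1ccccc1 | starting material
11 | (E)-5-[4-(furan-3-ylmethyl)furan-3-yl]-2-methylpent-2-enal | O=C/C(C)=C/CCc1cocc1Cc1ccoc1 | intermediate
12 | triethyl phosphonoacetate | CCOC(=O)CP(=O)(OCC)OCC | starting material
13 | ethyl (2E,4E)-7-[4-(furan-3-ylmethyl)furan-3-yl]-4-methylhepta-2,4-dienoate | CCOC(=O)/C=C/C(C)=C/CCc1cocc1Cc1ccoc1 | intermediate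
14 | (2E,4E)-7-[4-(furan-3-ylmethyl)furan-3-yl]-4-methylhepta-2,4-dien-1-ol | OC/C=C/C(C)=C/CCc1cocc1Cc1ccoc1 | intermediate
15 | 3-[(3E,5E)-7-bromo-4-methylhepta-3,5-dien-1-yl]-4-(furan-3-ylmethyl)furan | BrC/C=C/C(C)=C/CCc1cocc1Cc1ccoc1 | intermediate
16 | (R)-4-benzyl-3-propanoyloxazolidin-2-one | CCC(=O)N1[C@H](Cc2ccccc2)COC1=O | starting material
17 | sodium (Z)-enolate of 16 (formed in the flask) | C/C=C(\[O-])N1[C@H](Cc2ccccc2)COC1=O.[Na+] | intermediate
18 | (R)-4-benzyl-3-[(2S,4E,6E)-9-[4-(furan-3-ylmethyl)furan-3-yl]-2,6-dimethylnona-4,6-dienoyl]oxazolidin-2-one | CC(/C=C/C[C@H](C)C(=O)N1[C@H](Cc2ccccc2)COC1=O)=C\CCc1cocc1Cc1ccoc1 | intermediate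
19 | (2S,4E,6E)-9-[4-(furan-3-ylmethyl)furan-3-yl]-2,6-dimethylnona-4,6-dien-1-ol | CC(/C=C/C[C@H](C)CO)=C\CCc1cocc1Cc1ccoc1 | intermediate
20 | (2S,4E,6E)-9-[4-(furan-3-ylmethyl)furan-3-yl]-2,6-dimethylnona-4,6-dienal | CC(/C=C/C[C@H](C)C=O)=C\CCc1cocc1Cc1ccoc1 | intermediate
21 | dimethyl (1-diazo-2-oxopropyl)phosphonate | CC(=O)C(=[N+]=[N-])P(=O)(OC)OC | starting material
22 | 3-[(3E,5E,8S)-10-diazo-4,8-dimethyldeca-3,5,9-trien-1-yl]-4-(furan-3-ylmethyl)furan (formed in the flask) | CC(/C=C/C[C@H](C)C=C=[N+]=[N-])=C\CCc1cocc1Cc1ccoc1 | intermediate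
23 | 3-[(3E,5E,8S)-4,8-dimethyldeca-3,5-dien-9-yn-1-yl]-4-(furan-3-ylmethyl)furan | CC(/C=C/C[C@H](C)C#C)=C\CCc1cocc1Cc1ccoc1 | intermediate
24 | methyl propiolate | C#CC(=O)OC | starting material
25 | formaldehyde (monomer from paraformaldehyde) | C=O | starting material
26 | iodomagnesium 3-iodoallenolate of methyl propiolate (formed in the flask) | COC(O[Mg]I)=C=CI | intermediate
27 | methyl (Z)-2-(hydroxymethyl)-3-iodoprop-2-enoate | COC(=O)/C(CO)=C\I | intermediate
28 | (Z)-2-(hydroxymethyl)-3-iodoprop-2-enoic acid | OC(=O)/C(CO)=C\I | intermediate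
29 | (2Z,6S,8E,10E)-13-[4-(furan-3-ylmethyl)furan-3-yl]-2-(hydroxymethyl)-6,10-dimethyltrideca-2,8,10-trien-4-ynoic acid (formed in the flask) | CC(/C=C/C[C@H](C)C#C/C=C(/CO)C(=O)O)=C\CCc1cocc1Cc1ccoc1 | intermediate
30 | (5Z)-5-[(2S,4E,6E)-9-[4-(furan-3-ylmethyl)furan-3-yl]-2,6-dimethylnona-4,6-dien-1-ylidene]-3-(hydroxymethyl)furan-2(5H)-one | CC(/C=C/C[C@H](C)/C=C1/C=C(CO)C(=O)O1)=C\CCc1cocc1Cc1ccoc1 | target

**Count and risks**

Total step count: 15.
Longest linear sequence: 13 steps (steps 1–12 and 15, from 3,4-dibromofuran); the iodo acid branch is 2 steps (13, 14).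

Steps most likely to fail:

1. Step 15. The ring closure may go 6-endo-dig to the 2-pyranone, the alkyne may homocouple oxidatively, and if the cascade is slow the basic medium may erode C7 in the product through its extended 2-oxyfuran enolate. The fallback separates the two events and closes the ring under neutral conditions; it sets out from 23 and 27 and comes back to the route at 29 and then 30. Sonogashira coupling of 23 with ester 27 (PdCl2(PPh3)2, CuI, Et3N, THF, rt) should give methyl (2Z,6S,8E,10E)-13-[4-(furan-3-ylmethyl)furan-3-yl]-2-(hydroxymethyl)-6,10-dimethyltrideca-2,8,10-trien-4-ynoate F1. LiOH (THF/H2O, 0 °C) then frees acid 29, which is isolated this time. Silver(I)-catalysed 5-exo-dig cycloisomerisation (AgNO3, 10 mol %, acetone, rt) forms the same O1–C5 bond by anti addition and should give 30.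

2. Step 13. Formaldehyde may oligomerise faster than it is captured, the allenolate may simply be protonated to the 3-iodoacrylate, and the Z/E geometry may equilibrate. The fallback avoids 27 and 28 altogether; it sets out from 23 and comes back at 30. Anti addition of bromine to propiolic acid should give (E)-2,3-dibromoprop-2-enoic acid F2. Under the conditions of step 15 this couples with 23 at the β-C–Br bond (cis to CO2H) and lactonises through (2E,6S,8E,10E)-2-bromo-13-[4-(furan-3-ylmethyl)furan-3-yl]-6,10-dimethyltrideca-2,8,10-trien-4-ynoic acid F3 (not isolated). The product is (Z)-3-bromo-5-[(2S,4E,6E)-9-[4-(furan-3-ylmethyl)furan-3-yl]-2,6-dimethylnona-4,6-dien-1-ylidene]furan-2(5H)-one F4. Stille coupling of F4 with (tributylstannyl)methanol (Pd(PPh3)4, dioxane, 80 °C) then installs the hydroxymethyl group at C3 and should give 30.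

3. Step 12. The α-branched aldehyde may partly epimerise at C7 under K2CO3/MeOH before it is homologated. The fallback is a Corey–Fuchs sequence that keeps the aldehyde away from base; it sets out from 20 and comes back at 23. CBr4/PPh3 (CH2Cl2, 0 °C) should give 3-[(3E,5E,8S)-10,10-dibromo-4,8-dimethyldeca-3,5,9-trien-1-yl]-4-(furan-3-ylmethyl)furan F5. n-BuLi (2.1 equiv, THF, −78 °C) converts F5 by Br/Li exchange and 1,2-shift into lithium (3S,5E,7E)-10-[4-(furan-3-ylmethyl)furan-3-yl]-3,7-dimethyldeca-5,7-dien-1-yn-1-ide F6 (not isolated), and aqueous quench gives 23.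

Further compounds
F1 | step 15 | methyl (2Z,6S,8E,10E)-13-[4-(furan-3-ylmethyl)furan-3-yl]-2-(hydroxymethyl)-6,10-dimethyltrideca-2,8,10-trien-4-ynoate | CC(/C=C/C[C@H](C)C#C/C=C(/CO)C(=O)OC)=C\CCc1cocc1Cc1ccoc1
F2 | step 13 | (E)-2,3-dibromoprop-2-enoic acid | OC(=O)/C(Br)=C\Br
F3 | step 13 | (2E,6S,8E,10E)-2-bromo-13-[4-(furan-3-ylmethyl)furan-3-yl]-6,10-dimethyltrideca-2,8,10-trien-4-ynoic acid | CC(/C=C/C[C@H](C)C#C/C=C(/Br)C(=O)O)=C\CCc1cocc1Cc1ccoc1
F4 | step 13 | (Z)-3-bromo-5-[(2S,4E,6E)-9-[4-(furan-3-ylmethyl)furan-3-yl]-2,6-dimethylnona-4,6-dien-1-ylidene]furan-2(5H)-one | CC(/C=C/C[C@H](C)/C=C1/C=C(Br)C(=O)O1)=C\CCc1cocc1Cc1ccoc1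
F5 | step 12 | 3-[(3E,5E,8S)-10,10-dibromo-4,8-dimethyldeca-3,5,9-trien-1-yl]-4-(furan-3-ylmethyl)furan | CC(/C=C/C[C@H](C)C=C(Br)Br)=C\CCc1cocc1Cc1ccoc1
F6 | step 12 | lithium (3S,5E,7E)-10-[4-(furan-3-ylmethyl)furan-3-yl]-3,7-dimethyldeca-5,7-dien-1-yn-1-ide | CC(/C=C/C[C@H](C)C#C[Li])=C\CCc1cocc1Cc1ccoc1
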